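**Plan**
- Retrosynthesis first cuts the C9 angelate (esterification) and the C7–isopropenyl bond (opening of a 7α,8α-epoxide), leading back to a trans-fused Δ7-octalin with oxygen at C2 and C9.
- The bonds C3–C4 and C5–C10 are then cut together. Ring A carries its oxygen at C2, so with a C1=C2 silyl enol ether it is the retron of a Diels–Alder reaction between the 2-silyloxydiene C3=C2–C1=C10 and the alkene C4=C5. C5 and C10 are also the fusion atoms of ring B and are linked by C6–C9, so diene and dienophile sit on one chain.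
- Forward: an acyclic C12 tetraene is joined from tiglyl bromide, acetylene and 4-oxopent-2-enal (from 2-methylfuran). One intramolecular Diels–Alder reaction closes rings A and B together. Ring A is then adjusted (C2 ketone to axial acetate), followed by ring B (epoxide, isopropenyl, angelate).
- Stereochemistry: C9 comes from a catalytic enantioselective alkynylation and is the only center made by a chiral reagent. The E-alkene fixes the cis methyls at C4/C5, and the cycloaddition relays C9 to C10 and C5. C2 is set by equatorial hydride delivery, C8 and C7 by hydroxyl-directed epoxidation and trans-diaxial opening.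

Key step: step 7

Remark: the target is read as the trans-decalin 2α-acetoxy-9α-angeloyloxy-8α-hydroxy-7β-isopropenyl-4β,5β-dimethyl-10αH (2S,4S,5R,7R,8R,9S,10R; ester = (Z)-2-methylbut-2-enoate). Bicyclic intermediates are named as decalins with eremophilane locants (ring A = C1–C5, C10; ring B = C5–C10; methyls C15 on C4 and C14 on C5).

**Step 1**
Reactants: 1 (E)-2-methylbut-2-en-1-ol
Product: 2 (E)-1-bromo-2-methylbut-2-ene
Conditions: PBr3 (0.4 equiv), Et2O, −10 °C
Reagents that add atoms: phosphorus tribromide, BrP(Br)Br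
Why: Bromination of a primary allylic alcohol with PBr3 (SN2 on the phosphite ester) at low temperature keeps the E alkene and the primary position, no stereocenter being involved.

**Step 2**
Reactants: 2 (E)-1-bromo-2-methylbut-2-ene
Product: 3 (E)-4-methylhex-4-en-1-yne
Conditions: HC≡CMgBr (1.5 equiv), CuBr·SMe2 (5 mol %), THF, 0 °C to rt
Reagents that add atoms: ethynylmagnesium bromide, C#C[Mg]Br
Why: Copper-catalysed cross-coupling of an alkynyl Grignard reagent with a primary allylic bromide proceeds in the SN2 sense at the unhindered CH2 and gives the skipped enyne with the E alkene intact.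

**Step 3**
Reactants: 4 2-methylfuran
Product: 6 (E)-4-oxopent-2-enal, via (Z)-4-oxopent-2-enal 5 (not isolated)
Conditions: NBS (1.05 equiv), NaHCO3 (2 equiv), acetone/H2O 10:1, −15 °C; then pyridine (cat.), rt; used directly
Reagents that add atoms: water, O
Why: NBS-mediated oxidative ring opening of a 2-alkylfuran (bromination, hydration, loss of bromide) gives the cis-4-oxoenal, which the amine isomerises by reversible conjugate addition to the more stable E isomer.

**Step 4**
Reactants: 3 (E)-4-methylhex-4-en-1-yne; 6 (E)-4-oxopent-2-enal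
Product: 8 (3E,5S,9E)-5-hydroxy-9-methylundeca-3,9-dien-6-yn-2-one, via methyl[(4E)-4-methylhex-4-en-1-yn-1-yl]zinc 7 (not isolated)
Conditions: 3 (1.5 equiv), Me2Zn (3 equiv), (R,R)-2,6-bis{[2-(hydroxydiphenylmethyl)pyrrolidin-1-yl]methyl}-4-methylphenol (ProPhenol ligand, 10 mol %; its antipode instead if that is the one found to direct Re-face addition), Ph3PO (20 mol %), PhMe, 0 °C; then 6; then H2O
Reagents that add atoms: none
Why: Catalytic enantioselective alkynylzinc addition to an aldehyde (dinuclear zinc–ProPhenol catalysis) takes place at the aldehyde, not the ketone, and the chiral pocket delivers the alkynyl group to the Re face to set the 5S carbinol center, which becomes C9 of the target.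

**Step 5**
Reactants: 8 (3E,5S,9E)-5-hydroxy-9-methylundeca-3,9-dien-6-yn-2-one
Product: 9 (3E,5R,6Z,9E)-5-hydroxy-9-methylundeca-3,6,9-trien-2-one
Conditions: H2 (1 atm, stopped at 1 equiv), Pd/CaCO3 poisoned with Pb(OAc)2, quinoline, EtOAc, rt
Reagents that add atoms: none
Why: Lindlar semi-hydrogenation adds H2 syn to the alkyne on the poisoned palladium surface and stops at the Z-alkene, the alkyne being adsorbed far more strongly than the enone or the trisubstituted alkene; the carbinol center is untouched (its descriptor changes from S to R only through the priority rules).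

**Step 6**
Reactants: 9 (3E,5R,6Z,9E)-5-hydroxy-9-methylundeca-3,6,9-trien-2-one
Product: 10 (3E,5R,6Z,9E)-2,5-bis(tert-butyldimethylsilyloxy)-9-methylundeca-1,3,6,9-tetraene
Conditions: TBSOTf (2.4 equiv), Et3N (4 equiv), CH2Cl2, −78 to 0 °C
Reagents that add atoms: tert-butyldimethylsilyl triflate, CC(C)(C)[Si](C)(C)OS(=O)(=O)C(F)(F)F
Why: Silyl triflate with a tertiary amine silylates the secondary alcohol and soft-enolises the methyl ketone at its CH3 group, giving the cross-conjugated 2-silyloxy-1,3-diene with the E alkene retained.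

**Step 7**
Reactants: 10 (3E,5R,6Z,9E)-2,5-bis(tert-butyldimethylsilyloxy)-9-methylundeca-1,3,6,9-tetraene
Product: 11 2,9α-bis(tert-butyldimethylsilyloxy)-4β,5β-dimethyl-10αH-decalin-1,7-diene (trans-fused)
Conditions: PhMe (0.01 M), BHT (cat.), Et3N (cat.), base-washed sealed tube, 180 °C
Reagents that add atoms: none
Why: Heat drives a concerted, asynchronous [4πs+2πs] cycloaddition between the 2-silyloxydiene C3=C2–C1=C10 and the unactivated E-alkene C4=C5 held on the same chain; the closest known reaction type is the thermal type 1 intramolecular Diels–Alder reaction of 1,3,9-decatrienes that carry 2-silyloxydienes and unactivated dienophiles. Ring A closes as the six-membered cycloadduct ring (new bonds C3–C4 and C5–C10, new alkene C1=C2 as a silyl enol ether that marks C2 for oxygen), and ring B closes in the same event as a fused six-membered ring through the four-carbon tether C6–C9, whose Z-alkene C7=C8 removes two rotors and makes the tether a half-chair. C4 and C5 receive their cis methyls stereospecifically from the E geometry of the dienophile (suprafacial addition), and C10 receives its hydrogen trans to the C5 methyl from the E diene reacting through the tether-exo (anti) transition state. The absolute sense is relayed from C9: the dienophile adds to the diene face that leaves the OTBS group pseudo-equatorial, because the other face would place OTBS syn-axial to the C5 methyl on the forming ring B. The step therefore needs exo-tether and anti-OTBS selectivity; the second is secured by that 1,3-diaxial penalty, while the first rests only on the smaller group (CH3, not the substituted C4) taking the axial site at C5 in the half-chair and is expected to be moderate, so the isomers are separated at this stage.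

**Step 8**
Reactants: 11 2,9α-bis(tert-butyldimethylsilyloxy)-4β,5β-dimethyl-10αH-decalin-1,7-diene
Product: 12 9α-(tert-butyldimethylsilyloxy)-4β,5β-dimethyl-10αH-decalin-7-en-2-one
Conditions: Bu4NF (1.05 equiv), AcOH (1.2 equiv), THF, −78 to 0 °C
Reagents that add atoms: none
Why: Fluoride cleaves the Si–O bond of the silyl enol ether much faster than that of the secondary alkyl silyl ether and buffered protonation of the enolate at C1 gives the ketone (chemoselective desilylation; C1 is a CH2 group, so no stereocenter arises).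

**Step 9**
Reactants: 12 9α-(tert-butyldimethylsilyloxy)-4β,5β-dimethyl-10αH-decalin-7-en-2-one
Product: 13 9α-(tert-butyldimethylsilyloxy)-4β,5β-dimethyl-10αH-decalin-7-en-2α-ol
Conditions: LiBH(s-Bu)3 (1.3 equiv), THF, −78 °C; then H2O
Reagents that add atoms: none
Why: Reduction with a bulky trialkylborohydride delivers hydride along the equatorial trajectory (the axial one is blocked by the axial H-4 and H-10 on the α face), giving the axial 2α-alcohol, as in the reduction of 3-keto-5α-steroids to 3α-ols.

**Step 10**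
Reactants: 13 9α-(tert-butyldimethylsilyloxy)-4β,5β-dimethyl-10αH-decalin-7-en-2α-ol
Product: 14 2α-acetoxy-9α-(tert-butyldimethylsilyloxy)-4β,5β-dimethyl-10αH-decalin-7-ene
Conditions: Ac2O (2 equiv), Et3N (3 equiv), DMAP (cat.), CH2Cl2, rt
Reagents that add atoms: acetic anhydride, CC(=O)OC(C)=O
Why: DMAP-catalysed acylation of the only free hydroxyl with acetic anhydride, with retention at C2.

**Step 11**
Reactants: 14 2α-acetoxy-9α-(tert-butyldimethylsilyloxy)-4β,5β-dimethyl-10αH-decalin-7-ene
Product: 15 2α-acetoxy-4β,5β-dimethyl-10αH-decalin-7-en-9α-ol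
Conditions: HF·pyridine, pyridine/THF, 0 °C to rt
Reagents that add atoms: none
Why: Fluoride-mediated cleavage of the allylic silyl ether with buffered HF·pyridine leaves the acetate and the alkene intact.

**Step 12**
Reactants: 15 2α-acetoxy-4β,5β-dimethyl-10αH-decalin-7-en-9α-ol
Product: 16 2α-acetoxy-7α,8α-epoxy-4β,5β-dimethyl-10αH-decalin-9α-ol
Conditions: mCPBA (1.3 equiv), NaHCO3, CH2Cl2, 0 °C
Reagents that add atoms: 3-chloroperoxybenzoic acid, OOC(=O)c1cccc(Cl)c1
Why: Hydroxyl-directed (Henbest) peracid epoxidation: hydrogen bonding of the pseudo-equatorial 9α-hydroxyl to the peracid delivers oxygen to the α face of C7=C8, which is also the face away from the axial C5 methyl.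

**Step 13**
Reactants: 16 2α-acetoxy-7α,8α-epoxy-4β,5β-dimethyl-10αH-decalin-9α-ol
Product: 17 2α-acetoxy-7β-isopropenyl-4β,5β-dimethyl-10αH-decalin-8α,9α-diol
Conditions: CH2=C(CH3)MgBr (8 equiv), CuBr·SMe2 (4 equiv), THF/Et2O, −40 to 0 °C; then aq. NH4Cl
Reagents that add atoms: isopropenylmagnesium bromide, C=C(C)[Mg]Br
Why: Organocuprate opening of the epoxide by SN2 attack under Fürst–Plattner (trans-diaxial) control: attack at C7 from the β face (inversion) leads straight to the chair with axial 7β-isopropenyl and axial 8α-hydroxyl, C8 is shielded by the neighbouring alkoxide-bearing C9, and the acetate is not attacked by a cuprate at low temperature (close analogy: 2α,3α-epoxy-5α-steroids giving 2β-substituted 3α-ols).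

**Step 14**
Reactants: 17 2α-acetoxy-7β-isopropenyl-4β,5β-dimethyl-10αH-decalin-8α,9α-diol
Product: 18 2α-acetoxy-9α-angeloyloxy-7β-isopropenyl-4β,5β-dimethyl-10αH-decalin-8α-ol (target)
Conditions: angelic acid (1.3 equiv), 2,4,6-trichlorobenzoyl chloride (1.3 equiv), Et3N (1.5 equiv), PhMe, rt; then 17, PhMe, 75 °C
Reagents that add atoms: angelic acid [(Z)-2-methylbut-2-enoic acid], C/C=C(/C)C(=O)O
Why: Yamaguchi-type esterification through the mixed 2,4,6-trichlorobenzoic anhydride without a nucleophilic catalyst keeps the Z geometry of the angeloyl group, and the equatorial 9-hydroxyl reacts in preference to the axial 8-hydroxyl, which is flanked by the axial isopropenyl group.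

**Compound list**
1 | (E)-2-methylbut-2-en-1-ol | C/C=C(\C)CO | starting material
2 | (E)-1-bromo-2-methylbut-2-ene | C/C=C(\C)CBr | intermediate
3 | (E)-4-methylhex-4-en-1-yne | C#CC/C(C)=C/C | intermediate
4 | 2-methylfuran | Cc1ccco1 | starting material
5 | (Z)-4-oxopent-2-enal (not isolated) | CC(=O)/C=C\C=O | intermediate
6 | (E)-4-oxopent-2-enal | CC(=O)/C=C/C=O | intermediate
7 | methyl[(4E)-4-methylhex-4-en-1-yn-1-yl]zinc (not isolated) | C[Zn]C#CC/C(C)=C/C | intermediate
8 | (3E,5S,9E)-5-hydroxy-9-methylundeca-3,9-dien-6-yn-2-one | CC(=O)/C=C/[C@H](O)C#CC/C(C)=C/C | intermediate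
9 | (3E,5R,6Z,9E)-5-hydroxy-9-methylundeca-3,6,9-trien-2-one | CC(=O)/C=C/[C@H](O)/C=C\C/C(C)=C/C | intermediate
10 | (3E,5R,6Z,9E)-2,5-bis(tert-butyldimethylsilyloxy)-9-methylundeca-1,3,6,9-tetraene | C=C(O[Si](C)(C)C(C)(C)C)/C=C/[C@H](O[Si](C)(C)C(C)(C)C)/C=C\C/C(C)=C/C | intermediate
11 | 2,9α-bis(tert-butyldimethylsilyloxy)-4β,5β-dimethyl-10αH-decalin-1,7-diene (trans-fused) | C1C[C@]2(C)[C@@H](C)CC(O[Si](C)(C)C(C)(C)C)=C[C@H]2[C@H](O[Si](C)(C)C(C)(C)C)C=1 | intermediate
12 | 9α-(tert-butyldimethylsilyloxy)-4β,5β-dimethyl-10αH-decalin-7-en-2-one | C1C[C@]2(C)[C@@H](C)CC(=O)C[C@H]2[C@H](O[Si](C)(C)C(C)(C)C)C=1 | intermediate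
13 | 9α-(tert-butyldimethylsilyloxy)-4β,5β-dimethyl-10αH-decalin-7-en-2α-ol | C1C[C@]2(C)[C@@H](C)C[C@H](O)C[C@H]2[C@H](O[Si](C)(C)C(C)(C)C)C=1 | intermediate
14 | 2α-acetoxy-9α-(tert-butyldimethylsilyloxy)-4β,5β-dimethyl-10αH-decalin-7-ene | C1C[C@]2(C)[C@@H](C)C[C@H](OC(C)=O)C[C@H]2[C@H](O[Si](C)(C)C(C)(C)C)C=1 | intermediate
15 | 2α-acetoxy-4β,5β-dimethyl-10αH-decalin-7-en-9α-ol | C1C[C@]2(C)[C@@H](C)C[C@H](OC(C)=O)C[C@H]2[C@H](O)C=1 | intermediate
16 | 2α-acetoxy-7α,8α-epoxy-4β,5β-dimethyl-10αH-decalin-9α-ol | [C@@H]13C[C@]2(C)[C@@H](C)C[C@H](OC(C)=O)C[C@H]2[C@H](O)[C@@H]1O3 | intermediate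
17 | 2α-acetoxy-7β-isopropenyl-4β,5β-dimethyl-10αH-decalin-8α,9α-diol | C=C(C)[C@H]1C[C@]2(C)[C@@H](C)C[C@H](OC(C)=O)C[C@H]2[C@H](O)[C@@H]1O | intermediate
18 | 2α-acetoxy-9α-angeloyloxy-7β-isopropenyl-4β,5β-dimethyl-10αH-decalin-8α-ol (CNP0217919.1) | C=C(C)[C@H]1C[C@]2(C)[C@@H](C)C[C@H](OC(C)=O)C[C@H]2[C@H](OC(=O)/C(C)=C\C)[C@@H]1O | target

**Count**
Total steps: 14. Longest linear sequence: 13 steps (steps 1, 2 and 4–14; step 3 is the short side branch).

**Steps most likely to fail**

1. Step 7. At the temperature that an unactivated trisubstituted dienophile needs, discrimination between the tether-exo and tether-endo transition states (ring fusion) and between the two diene faces may be too small, and the silyl dienol ether may degrade before it cyclizes.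
Fallback: the dienophile is made electron-poor and the cycloaddition is run under Lewis acid, where the endo rule enforces the trans fusion; an ester stands in for the C15 methyl and is reduced away afterwards. It sets out from 6 and comes back at 11. Commercial methyl (E)-4-bromo-3-methylbut-2-enoate is coupled with ethynylmagnesium bromide (CuBr·SMe2 cat., THF, −30 °C) to methyl (E)-3-methylhex-2-en-5-ynoate F1. F1 is added to 6 under the conditions of step 4 to give methyl (2E,7S,8E)-7-hydroxy-3-methyl-10-oxoundeca-2,8-dien-5-ynoate F2. Lindlar semi-hydrogenation gives methyl (2E,5Z,7R,8E)-7-hydroxy-3-methyl-10-oxoundeca-2,5,8-trienoate F3. TBSOTf/Et3N at −78 °C (alcohol and ketone only) gives methyl (2E,5Z,7R,8E)-7,10-bis(tert-butyldimethylsilyloxy)-3-methylundeca-2,5,8,10-tetraenoate F4. EtAlCl2 (1.1 equiv), CH2Cl2, −78 to −20 °C closes both rings through the ester-endo transition state to the trans-fused 15-methyl ester of 11 (CO2Me in place of the C15 methyl, β) F5. i-Bu2AlH (CH2Cl2, −78 °C) reduces the ester to the 15-alcohol F6, MsCl/Et3N gives the 15-mesylate F7, and LiBHEt3 (THF, 0 °C to rt) displaces the mesylate with hydride to give 11.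

2. Step 13. The organometallic may attack the acetate, or the opening may be slow because the axial trajectory at C7 runs past the axial C5 methyl, so that basic side reactions take over.
Fallback: both esters are taken out of the organometallic step and installed at the end. It sets out from 13 and comes back at 18. Bu4NF (THF, rt) removes the silyl ether to give 4β,5β-dimethyl-10αH-decalin-7-ene-2α,9α-diol F8. mCPBA (directed by the 9-hydroxyl) gives 7α,8α-epoxy-4β,5β-dimethyl-10αH-decalin-2α,9α-diol F9. Excess isopropenylmagnesium bromide with CuI (10 mol %) in THF at −20 to 0 °C, now free to be forced because no ester is present, gives 7β-isopropenyl-4β,5β-dimethyl-10αH-decalin-2α,8α,9α-triol F10. Bu2SnO (PhMe, reflux, water removed) forms the 8,9-O-dibutylstannylene acetal of the triol F11, which commercial angelic anhydride acylates at the equatorial O9 to give 9α-angeloyloxy-7β-isopropenyl-4β,5β-dimethyl-10αH-decalin-2α,8α-diol F12. Ac2O/pyridine at 0 °C then acetylates the accessible axial 2-hydroxyl in preference to the hindered 8-hydroxyl and gives 18.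

3. Step 14. Regiocontrol between the two hydroxyls may be lost (8-O-acylation, diacylation, acyl migration), and the angeloyl unit may isomerize from Z to E at the temperature needed.
Fallback: the diol is activated as a tin acetal, which raises the nucleophilicity of the equatorial oxygen and allows acylation at room temperature. It sets out from 17 and comes back at 18. Bu2SnO (PhMe, reflux, water removed) gives the 8,9-O-dibutylstannylene acetal of 17 F13, and commercial angelic anhydride (PhMe, rt) acylates O9 to give 18.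

**Further compounds**
F1 | step 7 | methyl (E)-3-methylhex-2-en-5-ynoate | C#CC/C(C)=C/C(=O)OC
F2 | step 7 | methyl (2E,7S,8E)-7-hydroxy-3-methyl-10-oxoundeca-2,8-dien-5-ynoate | CC(=O)/C=C/[C@H](O)C#CC/C(C)=C/C(=O)OC
F3 | step 7 | methyl (2E,5Z,7R,8E)-7-hydroxy-3-methyl-10-oxoundeca-2,5,8-trienoate | CC(=O)/C=C/[C@H](O)/C=C\C/C(C)=C/C(=O)OC
F4 | step 7 | methyl (2E,5Z,7R,8E)-7,10-bis(tert-butyldimethylsilyloxy)-3-methylundeca-2,5,8,10-tetraenoate | C=C(O[Si](C)(C)C(C)(C)C)/C=C/[C@H](O[Si](C)(C)C(C)(C)C)/C=C\C/C(C)=C/C(=O)OC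
F5 | step 7 | methyl 2,9α-bis(tert-butyldimethylsilyloxy)-5β-methyl-10αH-decalin-1,7-diene-4β-carboxylate | C1C[C@]2(C)[C@@H](C(=O)OC)CC(O[Si](C)(C)C(C)(C)C)=C[C@H]2[C@H](O[Si](C)(C)C(C)(C)C)C=1
F6 | step 7 | [2,9α-bis(tert-butyldimethylsilyloxy)-5β-methyl-10αH-decalin-1,7-dien-4β-yl]methanol | C1C[C@]2(C)[C@@H](CO)CC(O[Si](C)(C)C(C)(C)C)=C[C@H]2[C@H](O[Si](C)(C)C(C)(C)C)C=1
F7 | step 7 | [2,9α-bis(tert-butyldimethylsilyloxy)-5β-methyl-10αH-decalin-1,7-dien-4β-yl]methyl methanesulfonate | C1C[C@]2(C)[C@@H](COS(C)(=O)=O)CC(O[Si](C)(C)C(C)(C)C)=C[C@H]2[C@H](O[Si](C)(C)C(C)(C)C)C=1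
F8 | step 13 | 4β,5β-dimethyl-10αH-decalin-7-ene-2α,9α-diol | C1C[C@]2(C)[C@@H](C)C[C@H](O)C[C@H]2[C@H](O)C=1
F9 | step 13 | 7α,8α-epoxy-4β,5β-dimethyl-10αH-decalin-2α,9α-diol | [C@@H]13C[C@]2(C)[C@@H](C)C[C@H](O)C[C@H]2[C@H](O)[C@@H]1O3
F10 | step 13 | 7β-isopropenyl-4β,5β-dimethyl-10αH-decalin-2α,8α,9α-triol | C=C(C)[C@H]1C[C@]2(C)[C@@H](C)C[C@H](O)C[C@H]2[C@H](O)[C@@H]1O
F11 | step 13 | 8,9-O-dibutylstannylene acetal of 7β-isopropenyl-4β,5β-dimethyl-10αH-decalin-2α,8α,9α-triol | C=C(C)[C@H]1C[C@]2(C)[C@@H](C)C[C@H](O)C[C@H]2[C@H](O[Sn]3(CCCC)CCCC)[C@@H]1O3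
F12 | step 13 | 9α-angeloyloxy-7β-isopropenyl-4β,5β-dimethyl-10αH-decalin-2α,8α-diol | C=C(C)[C@H]1C[C@]2(C)[C@@H](C)C[C@H](O)C[C@H]2[C@H](OC(=O)/C(C)=C\C)[C@@H]1O
F13 | step 14 | 8,9-O-dibutylstannylene acetal of 2α-acetoxy-7β-isopropenyl-4β,5β-dimethyl-10αH-decalin-8α,9α-diol | C=C(C)[C@H]1C[C@]2(C)[C@@H](C)C[C@H](OC(C)=O)C[C@H]2[C@H](O[Sn]3(CCCC)CCCC)[C@@H]1O3
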